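The route rests on cutting the trans C3–O and C2–isopropenyl bonds of the dihydrofuran ring back to the C2=C3 enol-ether bond of a flat benzofuran. In a single operation, catalyst-controlled oxygen transfer to that bond followed by anti attack of an isopropenyl cuprate at C2, the acetal carbon next to O1, sets both stereocentres and both bonds. The precursor is 6-methoxybenzofuran carrying the C5 acetyl as a dioxolane, made in four steps from 4-hydroxy-2-methoxyacetophenone. The Z acetoxymethylbutenoyl side chain is built separately from crotonaldehyde and attached to the C3 alkoxide; mild acid then frees the ketone.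

Key step: step 5

Assumption: (S,S)-(salen)MnCl, chloro[(S,S)-N,N′-bis(3,5-di-tert-butylsalicylidene)cyclohexane-1,2-diaminato]manganese (C36H52ClMnN2O2, trivalent manganese), is chosen because it oxidises indene on the face that corresponds to the (2R,3S)-epoxide of 7; should 7 show the opposite sense, the (R,R)-complex would be used.

Step 1
Reactants: 1 1-(4-hydroxy-2-methoxyphenyl)ethan-1-one
Product: 2 1-(4-hydroxy-5-iodo-2-methoxyphenyl)ethan-1-one
Conditions: NIS (1.05 equiv), TsOH·H2O (10 mol%), MeCN, 0 °C → rt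
Reagents that add atoms: N-iodosuccinimide, O=C1CCC(=O)N1I
Why: Electrophilic aromatic iodination should go to C5, ortho to the free hydroxyl and para to the methoxy group, because the other activated site, C3, is flanked by both oxygen substituents and is shielded from the bulky iodinating agent.

Step 2
Reactants: 2 1-(4-hydroxy-5-iodo-2-methoxyphenyl)ethan-1-one; 3 ethynyltrimethylsilane
Product: 4 1-{4-hydroxy-2-methoxy-5-[(trimethylsilyl)ethynyl]phenyl}ethan-1-one
Conditions: PdCl2(PPh3)2 (2 mol%), CuI (4 mol%), Et3N, THF, rt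
Reagents that add atoms: none
Why: Sonogashira coupling, in which zerovalent palladium inserts into the aryl C–I bond and the copper acetylide of 3 transmetalates, is reliable for ortho-iodophenols at room temperature, and any 2-silylbenzofuran formed by early ring closure converges to 6 in step 3.

Step 3
Reactants: 4 1-{4-hydroxy-2-methoxy-5-[(trimethylsilyl)ethynyl]phenyl}ethan-1-one
Product: 6 1-(6-methoxy-1-benzofuran-5-yl)ethan-1-one, via desilylated ethynylphenol 5 (not isolated)
Conditions: Bu4NF (2 equiv), THF, 65 °C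
Reagents that add atoms: none
Why: Fluoride cleaves the C(sp)–Si bond and the ammonium phenoxide adds to the terminal alkyne in a 5-endo-dig cycloisomerisation that is driven by formation of the aromatic furan ring.

Step 4
Reactants: 6 1-(6-methoxy-1-benzofuran-5-yl)ethan-1-one
Product: 7 6-methoxy-5-(2-methyl-1,3-dioxolan-2-yl)-1-benzofuran
Conditions: Me3SiOCH2CH2OSiMe3 (1.5 equiv), TMSOTf (5 mol%), CH2Cl2, −78 → −20 °C; pyridine quench
Reagents that add atoms: 1,2-bis(trimethylsilyloxy)ethane, C[Si](C)(C)OCCO[Si](C)(C)C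
Why: Noyori ketalisation is made irreversible by loss of hexamethyldisiloxane and runs cold enough to spare the acid-sensitive, electron-rich benzofuran.

Step 5
Reactants: 7 6-methoxy-5-(2-methyl-1,3-dioxolan-2-yl)-1-benzofuran; 8 isopropenylmagnesium bromide
Product: 10 (2R,3S)-6-methoxy-5-(2-methyl-1,3-dioxolan-2-yl)-2-(prop-1-en-2-yl)-2,3-dihydro-1-benzofuran-3-ol, via benzofuran 2,3-epoxide 9 (not isolated)
Conditions: (S,S)-(salen)MnCl (5 mol%), 4-phenylpyridine N-oxide (20 mol%), PhIO (1.1 equiv), 4 Å MS, CH2Cl2, −30 °C; cold solution cannulated into (CH2=CMe)2CuMgBr [from 8 (4 equiv), CuI (2 equiv), THF, −40 °C] at −78 °C, then −78 → −40 °C; aq NH4Cl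
Reagents that add atoms: iodosylbenzene, O=Ic1ccccc1
Why: Proposed new method: the oxomanganese species (pentavalent manganese) formed from (S,S)-(salen)MnCl and PhIO should transfer oxygen to one face of the electron-rich C2=C3 enol-ether bond of 7, breaking the furan aromaticity and giving cis-fused epoxide 9, whose C2 is an acetal carbon held between O1 and the oxirane oxygen. The soft magnesium cuprate should then displace the oxirane oxygen at C2 from the opposite face, by direct SN2 attack or by collapse of a tight ion pair stabilised by O1, forming the C2–isopropenyl bond and leaving the C3 alkoxide trans to it. The closest known reaction types are salen–manganese epoxidation of indene, chromenes and enol ethers, dioxirane epoxidation of benzofurans to labile 2,3-epoxides, and anti opening of glycal epoxides by organocuprates. No ring of the product is closed; the only ring formed is the transient oxirane, made by oxygen-atom transfer across C2=C3 and reopened in the same operation. C3 (S) is fixed by the catalyst-controlled choice of face and C2 (R) by stereospecific inversion relative to C3. The step needs enantiofacial selectivity (from the catalyst), opening at C2 and not at benzylic C3 (acetal activation by O1, a soft nucleophile, low temperature, and an N-oxide ligand and THF that mute Lewis acidity) and chemoselectivity (the isopropenyl alkene arrives after the oxidant, and the dioxolane keeps the ketone from the organometallic).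

Step 6
Reactants: 11 (2E)-but-2-enal
Product: 13 (2Z)-2-bromobut-2-enal, via 2,3-dibromobutanal 12 (not isolated)
Conditions: Br2 (1.0 equiv), CH2Cl2, 0 °C; then Et3N (1.2 equiv), 0 °C → rt
Reagents that add atoms: bromine, BrBr
Why: Bromination–dehydrobromination (anti addition of bromine, then amine-induced E1cB loss of HBr) should give the thermodynamically preferred Z α-bromoenal, in which the methyl group is trans to the formyl group and cis to bromine.

Step 7
Reactants: 13 (2Z)-2-bromobut-2-enal
Product: 14 (2Z)-2-bromobut-2-en-1-ol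
Conditions: NaBH4, CeCl3·7H2O, MeOH, 0 °C
Reagents that add atoms: none
Why: Luche reduction delivers hydride 1,2 to the enal without touching the vinyl bromide or the alkene geometry.

Step 8
Reactants: 14 (2Z)-2-bromobut-2-en-1-ol
Product: 16 (2Z)-2-(hydroxymethyl)but-2-enoic acid, via dilithiated alkoxide 15 (not isolated)
Conditions: t-BuLi (3.1 equiv), Et2O, −78 °C; CO2 (g), −78 °C → rt; aq HCl to pH 2
Reagents that add atoms: carbon dioxide, O=C=O
Why: After O-deprotonation, bromine–lithium exchange gives a vinyllithium that is configurationally stable at −78 °C, and carboxylation with retention puts the carboxyl group where bromine was, cis to the methyl group, which is the Z acid.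

Step 9
Reactants: 16 (2Z)-2-(hydroxymethyl)but-2-enoic acid
Product: 17 (2Z)-2-[(acetyloxy)methyl]but-2-enoic acid
Conditions: Ac2O (2.2 equiv), pyridine (3 equiv), CH2Cl2, 0 °C → rt; then H2O, THF; dilute acid work-up
Reagents that add atoms: acetic anhydride, CC(=O)OC(C)=O
Why: This is standard O-acetylation of a primary allylic alcohol, in which the mixed anhydride formed at the carboxyl group is hydrolysed during work-up and the short, cold contact with pyridine should leave the Z alkene unchanged.

Step 10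
Reactants: 17 (2Z)-2-[(acetyloxy)methyl]but-2-enoic acid
Product: 18 (2Z)-2-[(acetyloxy)methyl]but-2-enoyl chloride
Conditions: 1-chloro-N,N,2-trimethylprop-1-en-1-amine (1.1 equiv), CH2Cl2, 0 °C → rt; concentrate, use crude
Reagents that add atoms: 1-chloro-N,N,2-trimethylprop-1-en-1-amine, CC(C)=C(Cl)N(C)C
Why: The α-chloroenamine converts the acid to its chloride under neutral conditions without releasing HCl, which avoids acid-mediated Z to E isomerisation and allylic transposition of the acetate.

Step 11
Reactants: 10 (2R,3S)-6-methoxy-5-(2-methyl-1,3-dioxolan-2-yl)-2-(prop-1-en-2-yl)-2,3-dihydro-1-benzofuran-3-ol; 18 (2Z)-2-[(acetyloxy)methyl]but-2-enoyl chloride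
Product: 20 (2R,3S)-6-methoxy-5-(2-methyl-1,3-dioxolan-2-yl)-2-(prop-1-en-2-yl)-2,3-dihydro-1-benzofuran-3-yl (2Z)-2-[(acetyloxy)methyl]but-2-enoate, via lithium alkoxide 19 (not isolated)
Conditions: LiN(SiMe3)2 (1.0 equiv), THF, −78 °C; then 18 (1.5 equiv), −78 → −40 °C; aq NaHCO3
Reagents that add atoms: none
Why: O-acylation of a preformed lithium alkoxide by an acid chloride is fast at −78 °C and needs no nucleophilic amine catalyst, so the Z geometry and the allylic acetate of 18 are not exposed to addition–elimination or SN2′ pathways, and no bond at C2 or C3 is broken.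

Step 12
Reactants: 20 (2R,3S)-6-methoxy-5-(2-methyl-1,3-dioxolan-2-yl)-2-(prop-1-en-2-yl)-2,3-dihydro-1-benzofuran-3-yl (2Z)-2-[(acetyloxy)methyl]but-2-enoate
Product: 21 (2R,3S)-5-acetyl-6-methoxy-2-(prop-1-en-2-yl)-2,3-dihydro-1-benzofuran-3-yl (2Z)-2-[(acetyloxy)methyl]but-2-enoate
Conditions: PPTS (0.2 equiv), acetone/H2O (10:1), rt
Reagents that add atoms: water, O
Why: In this acid-catalysed ketal hydrolysis the dioxolane of an ortho,para-dioxygenated aryl methyl ketone ionises to a strongly stabilised oxocarbenium ion and is cleaved by a pyridinium buffer at room temperature, conditions under which the benzylic C3 ester, the allylic acetate and the Z alkene should persist.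

Compound list
1 | 1-(4-hydroxy-2-methoxyphenyl)ethan-1-one (4-hydroxy-2-methoxyacetophenone) | CC(=O)c1ccc(O)cc1OC | starting material
2 | 1-(4-hydroxy-5-iodo-2-methoxyphenyl)ethan-1-one | CC(=O)c1cc(I)c(O)cc1OC | intermediate
3 | ethynyltrimethylsilane | C#C[Si](C)(C)C | starting material
4 | 1-{4-hydroxy-2-methoxy-5-[(trimethylsilyl)ethynyl]phenyl}ethan-1-one | CC(=O)c1cc(C#C[Si](C)(C)C)c(O)cc1OC | intermediate
5 | 1-(5-ethynyl-4-hydroxy-2-methoxyphenyl)ethan-1-one (not isolated) | CC(=O)c1cc(C#C)c(O)cc1OC | intermediate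
6 | 1-(6-methoxy-1-benzofuran-5-yl)ethan-1-one | CC(=O)c1cc2ccoc2cc1OC | intermediate
7 | 6-methoxy-5-(2-methyl-1,3-dioxolan-2-yl)-1-benzofuran | COc1cc2occc2cc1C3(C)OCCO3 | intermediate
8 | isopropenylmagnesium bromide (prop-1-en-2-ylmagnesium bromide) | C=C(C)[Mg]Br | starting material
9 | (2R,3S)-2,3-epoxy-6-methoxy-5-(2-methyl-1,3-dioxolan-2-yl)-2,3-dihydro-1-benzofuran, oxirane cis-fused across C2–C3 (not isolated) | COc1cc2O[C@H]3O[C@H]3c2cc1C4(C)OCCO4 | intermediate
10 | (2R,3S)-6-methoxy-5-(2-methyl-1,3-dioxolan-2-yl)-2-(prop-1-en-2-yl)-2,3-dihydro-1-benzofuran-3-ol (trans) | C=C(C)[C@H]1Oc2cc(OC)c(C3(C)OCCO3)cc2[C@@H]1O | intermediate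
11 | (2E)-but-2-enal (crotonaldehyde) | C/C=C/C=O | starting material
12 | (2R*,3S*)-2,3-dibromobutanal, racemic anti adduct, one enantiomer drawn (not isolated) | C[C@H](Br)[C@H](Br)C=O | intermediate
13 | (2Z)-2-bromobut-2-enal | C/C=C(\Br)C=O | intermediate
14 | (2Z)-2-bromobut-2-en-1-ol | C/C=C(\Br)CO | intermediate
15 | lithium 2-lithiobut-2-en-1-olate, C–Li cis to the methyl group (not isolated) | C/C=C(\[Li])CO[Li] | intermediate
16 | (2Z)-2-(hydroxymethyl)but-2-enoic acid | C/C=C(\C(=O)O)CO | intermediate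
17 | (2Z)-2-[(acetyloxy)methyl]but-2-enoic acid | C/C=C(\C(=O)O)COC(C)=O | intermediate
18 | (2Z)-2-[(acetyloxy)methyl]but-2-enoyl chloride | C/C=C(\C(=O)Cl)COC(C)=O | intermediate
19 | lithium (2R,3S)-6-methoxy-5-(2-methyl-1,3-dioxolan-2-yl)-2-(prop-1-en-2-yl)-2,3-dihydro-1-benzofuran-3-olate (not isolated) | C=C(C)[C@H]1Oc2cc(OC)c(C3(C)OCCO3)cc2[C@@H]1O[Li] | intermediate
20 | (2R,3S)-6-methoxy-5-(2-methyl-1,3-dioxolan-2-yl)-2-(prop-1-en-2-yl)-2,3-dihydro-1-benzofuran-3-yl (2Z)-2-[(acetyloxy)methyl]but-2-enoate | C=C(C)[C@H]1Oc2cc(OC)c(C3(C)OCCO3)cc2[C@@H]1OC(=O)/C(=C\C)COC(C)=O | intermediate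
21 | (2R,3S)-5-acetyl-6-methoxy-2-(prop-1-en-2-yl)-2,3-dihydro-1-benzofuran-3-yl (2Z)-2-[(acetyloxy)methyl]but-2-enoate | C=C(C)[C@H]1Oc2cc(OC)c(C(C)=O)cc2[C@@H]1OC(=O)/C(=C\C)COC(C)=O | target

Total step count: 12.
Longest linear sequence: 7 steps (steps 1–5, 11 and 12 from 1; the side-chain branch, steps 6–10 followed by 11 and 12, is equally long).

Steps most likely to fail

Step 5 (proposed new method). Oxygen transfer to the aromatic furan bond may be slow or poorly face-selective. The epoxide may rearrange by hydride shift, or open reversibly to an achiral ortho-quinone methide and lose its configuration, before the cuprate reaches it. The nucleophile may also attack benzylic C3, or add syn. The fallback uses known reactions only, sets out from 2 and comes back at 21. Hydroboration of 2-methylbut-1-en-3-yne with pinacolborane (Cp2Zr(H)Cl cat., Et3N) should give 4,4,5,5-tetramethyl-2-[(1E)-3-methylbuta-1,3-dien-1-yl]-1,3,2-dioxaborolane F1. Suzuki–Miyaura coupling of F1 with 2 (Pd(PPh3)4, K2CO3, dioxane/H2O, 80 °C) should give 1-{4-hydroxy-2-methoxy-5-[(1E)-3-methylbuta-1,3-dien-1-yl]phenyl}ethan-1-one F2, which is protected (pivaloyl chloride, Et3N, CH2Cl2) as 4-acetyl-5-methoxy-2-[(1E)-3-methylbuta-1,3-dien-1-yl]phenyl 2,2-dimethylpropanoate F3. Shi epoxidation with the enantiomer of the fructose-derived ketone (from L-sorbose), Oxone (2KHSO5·KHSO4·K2SO4) and K2CO3 buffer in MeCN/dimethoxymethane/H2O at 0 °C should oxidise the trans-disubstituted styrenyl bond in preference to the 1,1-disubstituted one and give 4-acetyl-5-methoxy-2-[(2S,3S)-3-(prop-1-en-2-yl)oxiran-2-yl]phenyl 2,2-dimethylpropanoate F4. K2CO3 in MeOH should cleave the pivalate to 1-{4-hydroxy-2-methoxy-5-[(2S,3S)-3-(prop-1-en-2-yl)oxiran-2-yl]phenyl}ethan-1-one F5, whose phenoxide opens the oxirane 5-exo at the allylic carbon with inversion in the same flask. This gives 1-[(2R,3S)-3-hydroxy-6-methoxy-2-(prop-1-en-2-yl)-2,3-dihydro-1-benzofuran-5-yl]ethan-1-one F6. Because F6 carries no ketal, acylation with 18 (pyridine, CH2Cl2, 0 °C) leads directly to 21.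

Step 11. The side chain may lose its Z geometry or suffer SN2′ attack at the allylic acetate, its acetyl group may be transferred to the alkoxide, or the ester may eliminate to the aromatic benzofuran. The fallback carries the side-chain oxygen as a silyl ether and acetylates last; it sets out from 16 and 10 and comes back at 20. Silylation of 16 on both oxygens (TBSCl, imidazole, DMF) should give tert-butyl(dimethyl)silyl (2Z)-2-({[tert-butyl(dimethyl)silyl]oxy}methyl)but-2-enoate F7, and selective cleavage of the silyl ester (K2CO3, MeOH/H2O) should give (2Z)-2-({[tert-butyl(dimethyl)silyl]oxy}methyl)but-2-enoic acid F8. Yamaguchi esterification proceeds through (2Z)-2-({[tert-butyl(dimethyl)silyl]oxy}methyl)but-2-enoic 2,4,6-trichlorobenzoic anhydride F9 (2,4,6-trichlorobenzoyl chloride, Et3N, toluene). With 10 and DMAP at room temperature it should give (2R,3S)-6-methoxy-5-(2-methyl-1,3-dioxolan-2-yl)-2-(prop-1-en-2-yl)-2,3-dihydro-1-benzofuran-3-yl (2Z)-2-({[tert-butyl(dimethyl)silyl]oxy}methyl)but-2-enoate F10. Buffered fluoride (Bu4NF, AcOH, THF, 0 °C) should give (2R,3S)-6-methoxy-5-(2-methyl-1,3-dioxolan-2-yl)-2-(prop-1-en-2-yl)-2,3-dihydro-1-benzofuran-3-yl (2Z)-2-(hydroxymethyl)but-2-enoate F11, and acetylation (Ac2O, pyridine, 0 °C) gives 20.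

Step 8. The vinyllithium may isomerise or lose lithium oxide to an allene, and the small, water-soluble hydroxy acid may be poorly recovered. The fallback replaces the organolithium by palladium chemistry; it sets out from 14 and comes back at 16. Methoxycarbonylation of the vinyl bromide (PdCl2(PPh3)2, CO (1 atm), Et3N, MeOH, 60 °C), which proceeds with retention of alkene geometry, should give methyl (2Z)-2-(hydroxymethyl)but-2-enoate F12. Mild saponification (LiOH, THF/H2O, 0 °C) then gives 16.

Further compounds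
F1 | step 5 | 4,4,5,5-tetramethyl-2-[(1E)-3-methylbuta-1,3-dien-1-yl]-1,3,2-dioxaborolane | CC(=C)/C=C/B1OC(C)(C)C(C)(C)O1
F2 | step 5 | 1-{4-hydroxy-2-methoxy-5-[(1E)-3-methylbuta-1,3-dien-1-yl]phenyl}ethan-1-one | CC(=O)c1cc(/C=C/C(C)=C)c(O)cc1OC
F3 | step 5 | 4-acetyl-5-methoxy-2-[(1E)-3-methylbuta-1,3-dien-1-yl]phenyl 2,2-dimethylpropanoate | CC(C)(C)C(=O)Oc1cc(OC)c(C(C)=O)cc1/C=C/C(C)=C
F4 | step 5 | 4-acetyl-5-methoxy-2-[(2S,3S)-3-(prop-1-en-2-yl)oxiran-2-yl]phenyl 2,2-dimethylpropanoate | CC(C)(C)C(=O)Oc1cc(OC)c(C(C)=O)cc1[C@@H]2O[C@H]2C(C)=C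
F5 | step 5 | 1-{4-hydroxy-2-methoxy-5-[(2S,3S)-3-(prop-1-en-2-yl)oxiran-2-yl]phenyl}ethan-1-one | CC(=O)c1cc([C@@H]2O[C@H]2C(C)=C)c(O)cc1OC
F6 | step 5 | 1-[(2R,3S)-3-hydroxy-6-methoxy-2-(prop-1-en-2-yl)-2,3-dihydro-1-benzofuran-5-yl]ethan-1-one | C=C(C)[C@H]1Oc2cc(OC)c(C(C)=O)cc2[C@@H]1O
F7 | step 11 | tert-butyl(dimethyl)silyl (2Z)-2-({[tert-butyl(dimethyl)silyl]oxy}methyl)but-2-enoate | C/C=C(\C(=O)O[Si](C)(C)C(C)(C)C)CO[Si](C)(C)C(C)(C)C
F8 | step 11 | (2Z)-2-({[tert-butyl(dimethyl)silyl]oxy}methyl)but-2-enoic acid | C/C=C(\C(=O)O)CO[Si](C)(C)C(C)(C)C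
F9 | step 11 | (2Z)-2-({[tert-butyl(dimethyl)silyl]oxy}methyl)but-2-enoic 2,4,6-trichlorobenzoic anhydride | C/C=C(\C(=O)OC(=O)c1c(Cl)cc(Cl)cc1Cl)CO[Si](C)(C)C(C)(C)C
F10 | step 11 | (2R,3S)-6-methoxy-5-(2-methyl-1,3-dioxolan-2-yl)-2-(prop-1-en-2-yl)-2,3-dihydro-1-benzofuran-3-yl (2Z)-2-({[tert-butyl(dimethyl)silyl]oxy}methyl)but-2-enoate | C=C(C)[C@H]1Oc2cc(OC)c(C3(C)OCCO3)cc2[C@@H]1OC(=O)/C(=C\C)CO[Si](C)(C)C(C)(C)C
F11 | step 11 | (2R,3S)-6-methoxy-5-(2-methyl-1,3-dioxolan-2-yl)-2-(prop-1-en-2-yl)-2,3-dihydro-1-benzofuran-3-yl (2Z)-2-(hydroxymethyl)but-2-enoate | C=C(C)[C@H]1Oc2cc(OC)c(C3(C)OCCO3)cc2[C@@H]1OC(=O)/C(=C\C)CO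
F12 | step 8 | methyl (2Z)-2-(hydroxymethyl)but-2-enoate | C/C=C(\C(=O)OC)CO
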